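**Plan**
- Retrosynthesis cuts, in this order: the C3''–acyl bond (Friedel–Crafts); ring D across C5''–C6'', C3''–C4'' and C6''–C1'' into a 4-substituted 3-tert-butoxycyclobutenone and 1-(triisopropylsilyloxy)propyne; the cyclobutenone across C1–C2 and C3–C4 into a ketene and tert-butoxyacetylene; ring C (chalcone); the C8–allyl bond.
- Enabling feature: ring D carries oxygen on C2'', C4'' and C6'' in a 1,3,5 array, CH3 on C5'', the bridge CH2 on C1'' and hydrogen only on C3''. A vinylketene plus an ynol silyl ether delivers these oxygens as tert-butyl ether (C2''), silyl ether (C4'') and free phenol (C6'').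
- Forward: ring A is bought (phloroacetophenone); an allyl group is placed on the future C8 by Claisen rearrangement; ring B comes with anisaldehyde and ring C closes by Algar–Flynn–Oyamada oxidation; the allyl group is oxidised to the propanoic acid, whose ketene gives the cyclobutenone.
- Ring D is formed last by the benzannulation, then O-methylation at C6'', release of the C2'' and C4'' hydroxyls, acylation at C3'' and hydrogenolysis.
- Stereochemistry: the target has no stereocentre and no stereogenic double bond; the one sp3 centre made on the way (C4 of the cyclobutenone) is racemic and vanishes when ring D aromatises.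

Key step: step 13

Remarks: Fl stands for the 3,5,7-tris(benzyloxy)-2-(4-methoxyphenyl)-4-oxo-4H-chromen-8-yl group; ring D carbons are numbered C1'' (bearing the bridge CH2) to C6'' as in the target.
Assumption: the C2'' oxygen is carried as a tert-butyl ether, because Lewis-acid dealkylation of a primary alkyl ether beside an already hydrogen-bonded ketone would compete with cleavage of the hindered C6'' methyl ether; tert-butoxyacetylene is therefore prepared (steps 9 and 10), and 1-propynyllithium is taken as a stocked reagent.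

**Step 1**
Reactants: 1 2,4,6-trihydroxyacetophenone
Product: 2 1-[2,4-bis(benzyloxy)-6-hydroxyphenyl]ethan-1-one
Conditions: BnBr (2.1 equiv), K2CO3, DMF, 0 °C to rt
Reagents that add atoms: benzyl bromide BrCc1ccccc1
Why: Williamson etherification in which the para hydroxyl and one ortho hydroxyl are alkylated, whereas the remaining ortho hydroxyl is hydrogen-bonded to the acetyl carbonyl and resists a third alkylation under these conditions.

**Step 2**
Reactants: 2 1-[2,4-bis(benzyloxy)-6-hydroxyphenyl]ethan-1-one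
Product: 3 1-[2-(allyloxy)-4,6-bis(benzyloxy)phenyl]ethan-1-one
Conditions: allyl bromide, K2CO3, DMF, 60 °C
Reagents that add atoms: allyl bromide C=CCBr
Why: Williamson allylation of the chelated phenol under slightly more forcing conditions provides the aryl allyl ether needed for the sigmatropic shift.

**Step 3**
Reactants: 3 1-[2-(allyloxy)-4,6-bis(benzyloxy)phenyl]ethan-1-one
Product: 5 1-[3-allyl-4,6-bis(benzyloxy)-2-hydroxyphenyl]ethan-1-one, via ortho-dienone 4 (not isolated)
Conditions: PhNEt2, 195 °C, argon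
Reagents that add atoms: none
Why: Aromatic Claisen rearrangement in which the [3,3] shift can reach only the free ortho carbon (the other ortho position carries the acetyl group), and tautomerisation of the dienone places the allyl group on the carbon that becomes C8.

**Step 4**
Reactants: 5 1-[3-allyl-4,6-bis(benzyloxy)-2-hydroxyphenyl]ethan-1-one; 6 4-methoxybenzaldehyde
Product: 8 (E)-1-[3-allyl-4,6-bis(benzyloxy)-2-hydroxyphenyl]-3-(4-methoxyphenyl)prop-2-en-1-one, via aldol 7 (not isolated)
Conditions: KOH (50% aqueous), EtOH/THF, rt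
Reagents that add atoms: none
Why: Claisen–Schmidt condensation with the non-enolisable aldehyde, dehydration of the aldol giving the conjugated E-enone whose geometry is of no later consequence.

**Step 5**
Reactants: 8 (E)-1-[3-allyl-4,6-bis(benzyloxy)-2-hydroxyphenyl]-3-(4-methoxyphenyl)prop-2-en-1-one
Product: 10 8-allyl-5,7-bis(benzyloxy)-3-hydroxy-2-(4-methoxyphenyl)-4H-chromen-4-one, via trans-dihydroflavonol 9 (not isolated)
Conditions: 30% H2O2, 2 M NaOH, MeOH/THF, 0 °C to rt
Reagents that add atoms: hydrogen peroxide OO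
Why: Algar–Flynn–Oyamada oxidation, in which alkaline hydroperoxide brings about oxidative cyclisation of the 2'-hydroxychalcone to the dihydroflavonol and then its dehydrogenation to the flavonol, while the isolated allyl double bond is inert to nucleophilic peroxide.

**Step 6**
Reactants: 10 8-allyl-5,7-bis(benzyloxy)-3-hydroxy-2-(4-methoxyphenyl)-4H-chromen-4-one
Product: 11 8-allyl-3,5,7-tris(benzyloxy)-2-(4-methoxyphenyl)-4H-chromen-4-one
Conditions: BnBr, K2CO3, DMF, rt
Reagents that add atoms: benzyl bromide BrCc1ccccc1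
Why: Williamson benzylation of the acidic 3-hydroxyl protects the last free oxygen of the flavonol before the organoborane, acyl chloride and base chemistry that follows.

**Step 7**
Reactants: 11 8-allyl-3,5,7-tris(benzyloxy)-2-(4-methoxyphenyl)-4H-chromen-4-one
Product: 13 3-(Fl)propan-1-ol, via B-alkylborane 12 (not isolated)
Conditions: 9-BBN, THF, 0 °C to rt; then 30% H2O2, aqueous NaOAc, 0 °C
Reagents that add atoms: hydrogen peroxide OO
Why: Anti-Markovnikov hydroboration of the terminal alkene with the bulky and chemoselective 9-BBN followed by buffered peroxide oxidation should give the primary alcohol, the vinylogous-ester carbonyl of the chromone and the benzyl ethers being inert.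

**Step 8**
Reactants: 13 3-(Fl)propan-1-ol
Product: 15 3-(Fl)propanoic acid, via aldehyde 14 (not isolated)
Conditions: TEMPO (2,2,6,6-tetramethylpiperidin-1-oxyl, catalytic), PhI(OAc)2 (2.2 equiv), MeCN/pH 7 buffer, rt
Reagents that add atoms: water O
Why: The nitroxyl-catalysed oxidation with PhI(OAc)2 in aqueous acetonitrile takes a primary alcohol through the aldehyde hydrate to the acid under near-neutral conditions that spare benzyl ethers and electron-rich rings.

**Step 9**
Reactants: 16 trichloroethylene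
Product: 18 (E)-1-tert-butoxy-1,2-dichloroethene, via dichloroacetylene 17 (not isolated)
Conditions: KOt-Bu (1.1 equiv), THF, −40 °C to rt
Reagents that add atoms: potassium tert-butoxide CC(C)(C)[O-].[K+]
Why: Base-induced elimination gives dichloroacetylene in situ, to which tert-butoxide adds in anti fashion, the established entry to 1,2-dichlorovinyl ethers.

**Step 10**
Reactants: 18 (E)-1-tert-butoxy-1,2-dichloroethene
Product: 21 tert-butoxyacetylene, via chloroalkyne 19 (not isolated), via lithium acetylide 20 (not isolated)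
Conditions: n-BuLi (2.2 equiv), Et2O, −78 to −30 °C; then H2O, −78 °C; distil below 20 °C, store cold
Reagents that add atoms: none
Why: Lithiation with loss of LiCl gives the chloroalkyne, chlorine–lithium exchange the lithium alkoxyacetylide and protonation the terminal ynol ether, which is the standard second stage of the dichlorovinyl ether route.

**Step 11**
Reactants: 15 3-(Fl)propanoic acid; 21 tert-butoxyacetylene
Product: 24 racemic 3-tert-butoxy-4-(Fl-methyl)cyclobut-2-en-1-one, via acid chloride 22 (not isolated), via ketene 23 (not isolated)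
Conditions: (COCl)2, DMF (catalytic), CH2Cl2, 0 °C to rt, evaporate; then 21 (4 equiv), Et3N (slow addition), Et2O/CH2Cl2, 0 °C to rt
Reagents that add atoms: none
Why: Dehydrochlorination of the acyl chloride gives the monoalkylketene, which undergoes the known regiospecific thermal [2+2] cycloaddition with an alkoxyacetylene (nucleophilic CH carbon to the ketene carbonyl carbon) to give the racemic 3-alkoxy-4-alkylcyclobutenone, slow base addition and excess ynol ether at or below room temperature limiting ketene dimerisation and loss of isobutene from 21.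

**Step 12**
Reactants: 25 1-propynyllithium
Product: 27 1-(triisopropylsilyloxy)prop-1-yne, via lithium ynolate 26 (not isolated)
Conditions: t-BuOOH, LiN(SiMe3)2, THF, −78 °C; add to 25, −78 to 0 °C; then i-Pr3SiOTf, −78 to 0 °C
Reagents that add atoms: tert-butyl hydroperoxide CC(C)(C)OO; triisopropylsilyl trifluoromethanesulfonate CC(C)[Si](C(C)C)(C(C)C)OS(=O)(=O)C(F)(F)F
Why: Oxidation of the lithium acetylide by lithium tert-butylperoxide gives the ynolate, which the bulky silyl triflate captures on oxygen, a standard route to 1-siloxyalkynes.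

**Step 13**
Reactants: 24 racemic 3-tert-butoxy-4-(Fl-methyl)cyclobut-2-en-1-one; 27 1-(triisopropylsilyloxy)prop-1-yne
Product: 32 3,5,7-tris(benzyloxy)-8-{[2-tert-butoxy-6-hydroxy-5-methyl-4-(triisopropylsilyloxy)phenyl]methyl}-2-(4-methoxyphenyl)-4H-chromen-4-one, via vinylketene 28 (not isolated), via alkenylcyclobutenone 29 (not isolated), via dienylketene 30 (not isolated), via cyclohexadienone 31 (not isolated)
Conditions: 27 (2.5 equiv), toluene (0.1 M), 80 °C then 110 °C, argon, sealed tube
Reagents that add atoms: none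
Why: Heating opens 24 by a four-electron conrotatory electrocyclic reaction to vinylketene 28, the C4 side chain turning outward so that only hydrogen points into the future ring, and the ketene then adds 27 in a regiospecific [2+2] cycloaddition in which the methyl-bearing alkyne carbon bonds to the ketene carbonyl carbon (C5''–C6'') and the silyloxy-bearing carbon to the ketene alpha carbon (C3''–C4''), giving 29. A second four-electron opening gives dienylketene 30, and ring D is closed by a thermal disrotatory six-electron electrocyclization that re-forms C6''–C1'', followed by tautomerisation of dienone 31 to the phenol. The closest known reaction type is the Danheiser benzannulation of cyclobutenones with siloxyalkynes, applied here to a 3-alkoxy-4-alkylcyclobutenone. No stereocentre is created, and the racemic C4 centre of 24 is erased on aromatisation. The step needs regiocontrol in the ketene–alkyne cycloaddition, which the oxygen-induced polarisation of the ynol silyl ether secures, and it needs the alkyne to outrun self-reaction of the ketene, which an excess of 27 at moderate dilution should ensure.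

**Step 14**
Reactants: 32 the C6'' phenol from step 13
Product: 33 3,5,7-tris(benzyloxy)-8-{[2-tert-butoxy-6-methoxy-5-methyl-4-(triisopropylsilyloxy)phenyl]methyl}-2-(4-methoxyphenyl)-4H-chromen-4-one
Conditions: MeI, K2CO3, acetone, 50 °C
Reagents that add atoms: iodomethane CI
Why: Williamson methylation of the only free hydroxyl, the C6'' phenol flanked by CH3 and the bridge CH2, should proceed cleanly because the silyl and tert-butyl aryl ethers are stable to K2CO3 in acetone.

**Step 15**
Reactants: 33 the C6'' methyl ether from step 14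
Product: 35 3,5,7-tris(benzyloxy)-8-[(2,4-dihydroxy-6-methoxy-5-methylphenyl)methyl]-2-(4-methoxyphenyl)-4H-chromen-4-one, via monosilyl ether 34 (not isolated)
Conditions: CF3CO2H/CH2Cl2 (1:4), 1,3-dimethoxybenzene (10 equiv), 0 °C, evaporate; then Bu4NF, AcOH, THF, 0 °C
Reagents that add atoms: none
Why: Acidolysis of the aryl tert-butyl ether (the cation being captured by 1,3-dimethoxybenzene) followed by buffered fluoride cleavage of the aryl silyl ether frees the C2'' and C4'' hydroxyls while benzyl and methyl ethers are untouched.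

**Step 16**
Reactants: 36 3-(4-hydroxyphenyl)propanoic acid
Product: 37 3-[4-(benzyloxy)phenyl]propanoic acid
Conditions: BnBr (1.1 equiv), NaOH (2.2 equiv), EtOH/H2O, reflux; then aqueous HCl
Reagents that add atoms: benzyl bromide BrCc1ccccc1
Why: Williamson benzylation of the phenoxide in aqueous ethanolic NaOH, where the carboxylate is a much poorer nucleophile and any benzyl ester formed is saponified in situ.

**Step 17**
Reactants: 35 the ring D resorcinol from step 15; 37 3-[4-(benzyloxy)phenyl]propanoic acid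
Product: 39 3,5,7-tris(benzyloxy)-8-({3-[3-(4-benzyloxyphenyl)propanoyl]-2,4-dihydroxy-6-methoxy-5-methylphenyl}methyl)-2-(4-methoxyphenyl)-4H-chromen-4-one, via acid chloride 38 (not isolated)
Conditions: 37, (COCl)2, DMF (catalytic), CH2Cl2, rt, evaporate; then 35, TiCl4 (2.5 equiv), CH2Cl2, −40 to 0 °C; aqueous HCl
Reagents that add atoms: none
Why: Friedel–Crafts ortho-acylation of the titanium aryloxide of the phloroglucinol-type ring should take place at C3'', the only unsubstituted carbon of ring D and one lying between two oxygens, whereas ring A and ring B are deactivated by the chromone and the low temperature is chosen to keep the aryl benzyl ethers intact.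

**Step 18**
Reactants: 39 the tetrabenzyl ether from step 17
Product: 40 4'''-hydroxytrianguletin
Conditions: H2 (1 atm), 10% Pd/C, EtOAc/MeOH, rt
Reagents that add atoms: none
Why: Hydrogenolysis of the four aryl benzyl ethers over Pd/C should leave the doubly hydrogen-bonded aryl ketone, the chromone double bond, the diarylmethane and the two methyl ethers unreduced at one atmosphere of H2 and room temperature.

**Compound list**
1 | 2,4,6-trihydroxyacetophenone | CC(=O)c1c(O)cc(O)cc1O | starting material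
2 | 1-[2,4-bis(benzyloxy)-6-hydroxyphenyl]ethan-1-one | CC(=O)c1c(O)cc(OCc2ccccc2)cc1OCc1ccccc1 | intermediate
3 | 1-[2-(allyloxy)-4,6-bis(benzyloxy)phenyl]ethan-1-one | CC(=O)c1c(OCC=C)cc(OCc2ccccc2)cc1OCc1ccccc1 | intermediate
4 | racemic 2-acetyl-6-allyl-3,5-bis(benzyloxy)cyclohexa-2,4-dien-1-one | CC(=O)C1=C(OCc2ccccc2)C=C(OCc2ccccc2)C(CC=C)C1=O | intermediate
5 | 1-[3-allyl-4,6-bis(benzyloxy)-2-hydroxyphenyl]ethan-1-one | CC(=O)c1c(O)c(CC=C)c(OCc2ccccc2)cc1OCc1ccccc1 | intermediate
6 | 4-methoxybenzaldehyde | COc1ccc(C=O)cc1 | starting material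
7 | racemic 1-[3-allyl-4,6-bis(benzyloxy)-2-hydroxyphenyl]-3-hydroxy-3-(4-methoxyphenyl)propan-1-one | COc1ccc(C(O)CC(=O)c2c(O)c(CC=C)c(OCc3ccccc3)cc2OCc2ccccc2)cc1 | intermediate
8 | (E)-1-[3-allyl-4,6-bis(benzyloxy)-2-hydroxyphenyl]-3-(4-methoxyphenyl)prop-2-en-1-one | COc1ccc(/C=C/C(=O)c2c(O)c(CC=C)c(OCc3ccccc3)cc2OCc2ccccc2)cc1 | intermediate
9 | racemic trans-(2R*,3R*)-8-allyl-5,7-bis(benzyloxy)-3-hydroxy-2-(4-methoxyphenyl)chroman-4-one (one enantiomer drawn) | COc1ccc([C@H]2Oc3c(CC=C)c(OCc4ccccc4)cc(OCc4ccccc4)c3C(=O)[C@@H]2O)cc1 | intermediate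
10 | 8-allyl-5,7-bis(benzyloxy)-3-hydroxy-2-(4-methoxyphenyl)-4H-chromen-4-one | C=CCc1c(OCc2ccccc2)cc(OCc2ccccc2)c2c(=O)c(O)c(-c3ccc(OC)cc3)oc12 | intermediate
11 | 8-allyl-3,5,7-tris(benzyloxy)-2-(4-methoxyphenyl)-4H-chromen-4-one | C=CCc1c(OCc2ccccc2)cc(OCc2ccccc2)c2c(=O)c(OCc3ccccc3)c(-c3ccc(OC)cc3)oc12 | intermediate
12 | 9-[3-(Fl)propyl]-9-borabicyclo[3.3.1]nonane | C(CCc1c(OCc2ccccc2)cc(OCc2ccccc2)c2c(=O)c(OCc3ccccc3)c(-c3ccc(OC)cc3)oc12)B1C2CCCC1CCC2 | intermediate
13 | 3-(Fl)propan-1-ol | OCCCc1c(OCc2ccccc2)cc(OCc2ccccc2)c2c(=O)c(OCc3ccccc3)c(-c3ccc(OC)cc3)oc12 | intermediate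
14 | 3-(Fl)propanal | O=CCCc1c(OCc2ccccc2)cc(OCc2ccccc2)c2c(=O)c(OCc3ccccc3)c(-c3ccc(OC)cc3)oc12 | intermediate
15 | 3-(Fl)propanoic acid | OC(=O)CCc1c(OCc2ccccc2)cc(OCc2ccccc2)c2c(=O)c(OCc3ccccc3)c(-c3ccc(OC)cc3)oc12 | intermediate
16 | trichloroethylene | ClC=C(Cl)Cl | starting material
17 | dichloroacetylene | ClC#CCl | intermediate
18 | (E)-1-tert-butoxy-1,2-dichloroethene | CC(C)(C)O/C(Cl)=C\Cl | intermediate
19 | 1-tert-butoxy-2-chloroethyne | CC(C)(C)OC#CCl | intermediate
20 | lithium tert-butoxyacetylide | [Li]C#COC(C)(C)C | intermediate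
21 | tert-butoxyacetylene | C#COC(C)(C)C | intermediate
22 | 3-(Fl)propanoyl chloride | ClC(=O)CCc1c(OCc2ccccc2)cc(OCc2ccccc2)c2c(=O)c(OCc3ccccc3)c(-c3ccc(OC)cc3)oc12 | intermediate
23 | 3-(Fl)prop-1-en-1-one (monoalkylketene) | O=C=CCc1c(OCc2ccccc2)cc(OCc2ccccc2)c2c(=O)c(OCc3ccccc3)c(-c3ccc(OC)cc3)oc12 | intermediate
24 | racemic 3-tert-butoxy-4-(Fl-methyl)cyclobut-2-en-1-one | CC(C)(C)OC1=CC(=O)C1Cc1c(OCc2ccccc2)cc(OCc2ccccc2)c2c(=O)c(OCc3ccccc3)c(-c3ccc(OC)cc3)oc12 | intermediate
25 | 1-propynyllithium | [Li]C#CC | starting material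
26 | lithium prop-1-yn-1-olate | CC#C[O-].[Li+] | intermediate
27 | 1-(triisopropylsilyloxy)prop-1-yne | CC#CO[Si](C(C)C)(C(C)C)C(C)C | intermediate
28 | (3Z)-3-tert-butoxy-5-(Fl)penta-1,3-dien-1-one | O=C=C/C(OC(C)(C)C)=C/Cc1c(OCc2ccccc2)cc(OCc2ccccc2)c2c(=O)c(OCc3ccccc3)c(-c3ccc(OC)cc3)oc12 | intermediate
29 | racemic 4-[(1Z)-1-tert-butoxy-3-(Fl)prop-1-en-1-yl]-2-methyl-3-(triisopropylsilyloxy)cyclobut-2-en-1-one | O=C1C(C)=C(O[Si](C(C)C)(C(C)C)C(C)C)C1/C(OC(C)(C)C)=C/Cc1c(OCc2ccccc2)cc(OCc2ccccc2)c2c(=O)c(OCc3ccccc3)c(-c3ccc(OC)cc3)oc12 | intermediate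
30 | (3E,5Z)-5-tert-butoxy-2-methyl-7-(Fl)-3-(triisopropylsilyloxy)hepta-1,3,5-trien-1-one | O=C=C(C)/C(O[Si](C(C)C)(C(C)C)C(C)C)=C\C(OC(C)(C)C)=C\Cc1c(OCc2ccccc2)cc(OCc2ccccc2)c2c(=O)c(OCc3ccccc3)c(-c3ccc(OC)cc3)oc12 | intermediate
31 | racemic 5-tert-butoxy-6-(Fl-methyl)-2-methyl-3-(triisopropylsilyloxy)cyclohexa-2,4-dien-1-one | O=C1C(C)=C(O[Si](C(C)C)(C(C)C)C(C)C)C=C(OC(C)(C)C)C1Cc1c(OCc2ccccc2)cc(OCc2ccccc2)c2c(=O)c(OCc3ccccc3)c(-c3ccc(OC)cc3)oc12 | intermediate
32 | 3,5,7-tris(benzyloxy)-8-{[2-tert-butoxy-6-hydroxy-5-methyl-4-(triisopropylsilyloxy)phenyl]methyl}-2-(4-methoxyphenyl)-4H-chromen-4-one | CC(C)(C)Oc1cc(O[Si](C(C)C)(C(C)C)C(C)C)c(C)c(O)c1Cc1c(OCc2ccccc2)cc(OCc2ccccc2)c2c(=O)c(OCc3ccccc3)c(-c3ccc(OC)cc3)oc12 | intermediate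
33 | 3,5,7-tris(benzyloxy)-8-{[2-tert-butoxy-6-methoxy-5-methyl-4-(triisopropylsilyloxy)phenyl]methyl}-2-(4-methoxyphenyl)-4H-chromen-4-one | CC(C)(C)Oc1cc(O[Si](C(C)C)(C(C)C)C(C)C)c(C)c(OC)c1Cc1c(OCc2ccccc2)cc(OCc2ccccc2)c2c(=O)c(OCc3ccccc3)c(-c3ccc(OC)cc3)oc12 | intermediate
34 | 3,5,7-tris(benzyloxy)-8-{[2-hydroxy-6-methoxy-5-methyl-4-(triisopropylsilyloxy)phenyl]methyl}-2-(4-methoxyphenyl)-4H-chromen-4-one | Oc1cc(O[Si](C(C)C)(C(C)C)C(C)C)c(C)c(OC)c1Cc1c(OCc2ccccc2)cc(OCc2ccccc2)c2c(=O)c(OCc3ccccc3)c(-c3ccc(OC)cc3)oc12 | intermediate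
35 | 3,5,7-tris(benzyloxy)-8-[(2,4-dihydroxy-6-methoxy-5-methylphenyl)methyl]-2-(4-methoxyphenyl)-4H-chromen-4-one | Oc1cc(O)c(C)c(OC)c1Cc1c(OCc2ccccc2)cc(OCc2ccccc2)c2c(=O)c(OCc3ccccc3)c(-c3ccc(OC)cc3)oc12 | intermediate
36 | 3-(4-hydroxyphenyl)propanoic acid | O=C(O)CCc1ccc(O)cc1 | starting material
37 | 3-[4-(benzyloxy)phenyl]propanoic acid | O=C(O)CCc1ccc(OCc2ccccc2)cc1 | intermediate
38 | 3-[4-(benzyloxy)phenyl]propanoyl chloride | O=C(Cl)CCc1ccc(OCc2ccccc2)cc1 | intermediate
39 | 3,5,7-tris(benzyloxy)-8-({3-[3-(4-benzyloxyphenyl)propanoyl]-2,4-dihydroxy-6-methoxy-5-methylphenyl}methyl)-2-(4-methoxyphenyl)-4H-chromen-4-one | COc1c(C)c(O)c(C(=O)CCc2ccc(OCc3ccccc3)cc2)c(O)c1Cc1c(OCc2ccccc2)cc(OCc2ccccc2)c2c(=O)c(OCc3ccccc3)c(-c3ccc(OC)cc3)oc12 | intermediate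
40 | 4'''-hydroxytrianguletin, 8-({2,4-dihydroxy-3-[3-(4-hydroxyphenyl)propanoyl]-6-methoxy-5-methylphenyl}methyl)-3,5,7-trihydroxy-2-(4-methoxyphenyl)-4H-chromen-4-one | COc1c(C)c(O)c(C(=O)CCc2ccc(O)cc2)c(O)c1Cc1c(O)cc(O)c2c(=O)c(O)c(-c3ccc(OC)cc3)oc12 | target

**Totals**
Total step count: 18.
Longest linear sequence: 14 steps (steps 1–8, 11, 13, 14, 15, 17 and 18).

**Steps most likely to fail, with fallbacks**

Step 13. The vinylketene may be consumed by self-addition or by acylating the product phenol, or the tert-butyl enol ether may lose isobutene, before the cycloaddition with the siloxyalkyne takes place. The fallback brings ring D in ready-made and joins it to the flavone by an acid-mediated Friedel–Crafts benzylation; it sets out from 11 and 37 and returns to the route at 39. Double-bond migration in 11 (RuHCl(CO)(PPh3)3 catalytic, toluene, 80 °C) should give the 8-[(E)-prop-1-enyl]flavone F1. Lemieux–Johnson cleavage (OsO4 catalytic, NaIO4, 2,6-lutidine, dioxane/H2O) should give the 8-carbaldehyde F2, and NaBH4 (THF/MeOH, 0 °C) the 8-(hydroxymethyl)flavone F3. In parallel, acid chloride 38 (from 37) acylates commercial 2-methylphloroglucinol under the conditions of step 17 to the acylphloroglucinol F4. Monomethylation of its most acidic, non-chelated hydroxyl para to the acyl group (Me2SO4, 1 equiv, K2CO3, acetone) gives F5, whose single free ring carbon corresponds to C1''. Ionisation of F3 with catalytic BF3·OEt2 (CH2Cl2/dioxane, 0 °C) in the presence of F5 should form the C8–CH2–C1'' bridge and give 39, from which step 18 is run.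

Step 11. Oligomerisation of the amine-generated monoalkylketene, or thermal decay of the ynol ether, may outpace the cycloaddition. The fallback generates the same ketene 23 without amine by Wolff rearrangement; it sets out from 11 and returns at 24. Lemieux–Johnson cleavage of 11 gives the arylacetaldehyde F6, and Pinnick oxidation (NaClO2, NaH2PO4, 2-methyl-2-butene) the arylacetic acid F7. Oxalyl chloride gives the acid chloride F8, and trimethylsilyldiazomethane the diazoketone F9. Irradiation of F9 with blue light (about 450 nm, beyond the flavone absorption) at room temperature in the presence of excess 21 should release 23 slowly and give 24.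

Step 17. The Lewis acid may cleave benzyl ethers, the liberated benzyl cations may alkylate the electron-rich rings, or the acyl chloride may cyclise onto its own ring. The fallback removes the benzyl groups first and acylates without protecting groups; it sets out from 35 and 36 and returns at 40. Hydrogenolysis of 35 (H2, Pd/C, EtOAc/MeOH) gives the pentaphenol F10. F10 is acylated with the unprotected acid 36 in BF3·OEt2/dioxane at 70 °C, the classical dihydrochalcone synthesis. Ring D is the only phloroglucinol-type nucleus with a free position, so acylation should occur at C3'' and give 40 directly.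

**Further compounds**
F1 | step 13 | 3,5,7-tris(benzyloxy)-2-(4-methoxyphenyl)-8-[(E)-prop-1-en-1-yl]-4H-chromen-4-one | C/C=C/c1c(OCc2ccccc2)cc(OCc2ccccc2)c2c(=O)c(OCc3ccccc3)c(-c3ccc(OC)cc3)oc12
F2 | step 13 | 3,5,7-tris(benzyloxy)-2-(4-methoxyphenyl)-4-oxo-4H-chromene-8-carbaldehyde | O=Cc1c(OCc2ccccc2)cc(OCc2ccccc2)c2c(=O)c(OCc3ccccc3)c(-c3ccc(OC)cc3)oc12
F3 | step 13 | 3,5,7-tris(benzyloxy)-8-(hydroxymethyl)-2-(4-methoxyphenyl)-4H-chromen-4-one | OCc1c(OCc2ccccc2)cc(OCc2ccccc2)c2c(=O)c(OCc3ccccc3)c(-c3ccc(OC)cc3)oc12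
F4 | step 13 | 3-[4-(benzyloxy)phenyl]-1-(2,4,6-trihydroxy-3-methylphenyl)propan-1-one | Cc1c(O)cc(O)c(C(=O)CCc2ccc(OCc3ccccc3)cc2)c1O
F5 | step 13 | 3-[4-(benzyloxy)phenyl]-1-(2,6-dihydroxy-4-methoxy-3-methylphenyl)propan-1-one | COc1cc(O)c(C(=O)CCc2ccc(OCc3ccccc3)cc2)c(O)c1C
F6 | step 11 | 2-(Fl)acetaldehyde | O=CCc1c(OCc2ccccc2)cc(OCc2ccccc2)c2c(=O)c(OCc3ccccc3)c(-c3ccc(OC)cc3)oc12
F7 | step 11 | 2-(Fl)acetic acid | OC(=O)Cc1c(OCc2ccccc2)cc(OCc2ccccc2)c2c(=O)c(OCc3ccccc3)c(-c3ccc(OC)cc3)oc12
F8 | step 11 | 2-(Fl)acetyl chloride | ClC(=O)Cc1c(OCc2ccccc2)cc(OCc2ccccc2)c2c(=O)c(OCc3ccccc3)c(-c3ccc(OC)cc3)oc12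
F9 | step 11 | 1-diazo-3-(Fl)propan-2-one | [N-]=[N+]=CC(=O)Cc1c(OCc2ccccc2)cc(OCc2ccccc2)c2c(=O)c(OCc3ccccc3)c(-c3ccc(OC)cc3)oc12
F10 | step 17 | 8-[(2,4-dihydroxy-6-methoxy-5-methylphenyl)methyl]-3,5,7-trihydroxy-2-(4-methoxyphenyl)-4H-chromen-4-one | Oc1cc(O)c(C)c(OC)c1Cc1c(O)cc(O)c2c(=O)c(O)c(-c3ccc(OC)cc3)oc12
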